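C1–C9 number the bicyclo[3.3.1]nonane-2,4,9-trione core (C1 benzoyl, C5 geranyl, C8 CMe2). C7–C10–C11–C3 is the two-carbon bridge, C3/C11/C12(Me2)/C13/C14 the cyclopentane, and C15 the carbinol carbon.
Enabling feature: ring A (C1–C5, C9) is a cyclohexane-1,3,5-trione. Its C4 ketone sits in the cyclopentane-fused seven-membered ring C3–C4–C5–C6–C7–C10–C11 between its two α-carbons C3 and C5. C2–C1–C9 is a benzoylmalonyl unit held on C7 through C8.
Cuts, in order: O–Si; C5–C9 together with C2–C3; C1–COPh; C5–geranyl; the C5 methylene (ring expansion); C7–C8 (radical conjugate addition); C6=C7 and C10–C11 (cyclohexenone annulation); then the cyclopentene back to (R)-carvone by ring contraction.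
Forward ring order: carvone ring, acetylcyclopentene, cis-hydrindenone, hydroazulenone, then ring B, ring A and the second seven-membered ring in one operation.
Stereochemistry: C13 comes from (R)-carvone. C11 is set by addition anti to the C13 side chain. C7 is set by axial, convex-face radical addition trans to the C11–C12 bond. C1, C3 and C5 are set by the C7–C8–C1 tether in the key step. The E-alkene comes from geranyl bromide.

Key step: step 19

Remark: C3 and C5 stay epimerizable up to step 19, are drawn as one epimer each and are erased by enolization in the key step. Metal enolates and salts that exist only between two additions are not numbered.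

Step 1
Reactants: 1 (R)-(−)-carvone
Product: 2 (5R,6S)-6-methylcarvone
Conditions: LiN(i-Pr)2, THF, −78 °C; MeI, −78 to 0 °C
Reagents that add atoms: iodomethane, CI
Why: Kinetic deprotonation of the cross-conjugated enone occurs only at the α′ methylene (future C12), and the lithium enolate should be methylated anti to the isopropenyl group (enolate alkylation); the new centre disappears in step 2.

Step 2
Reactants: 2 (5R,6S)-6-methylcarvone
Product: 3 (5S)-6,6-dimethylcarvone
Conditions: LiN(i-Pr)2, THF, −78 °C; MeI, −78 °C to rt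
Reagents that add atoms: iodomethane, CI
Why: A second kinetic enolization removes the only α′ hydrogen left, and methylation completes the gem-dimethyl carbon C12 (enolate alkylation, the known two-stage α′,α′-dimethylation of carvone); C13 is untouched, and only its descriptor changes.

Step 3
Reactants: 3 (5S)-6,6-dimethylcarvone
Product: 4 (5R)-5-(2-hydroxypropan-2-yl)-2,6,6-trimethylcyclohex-2-en-1-one
Conditions: Co(acac)2 (cat.), PhSiH3, O2 (1 atm), THF, rt; aq. Na2S2O3
Reagents that add atoms: dioxygen, O=O
Why: Mukaiyama hydration: the cobalt hydride made from PhSiH3 passes a hydrogen atom to the electron-rich 1,1-disubstituted alkene, O2 traps the tertiary radical at C15, and the electron-poor, hindered enone should be left alone; no stereocentre is formed.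

Step 4
Reactants: 4 (5R)-5-(2-hydroxypropan-2-yl)-2,6,6-trimethylcyclohex-2-en-1-one
Product: 5 triethylsilyl ether of 4
Conditions: Et3SiOSO2CF3, 2,6-lutidine, CH2Cl2, 0 °C
Reagents that add atoms: triethylsilyl triflate, CC[Si](CC)(CC)OS(=O)(=O)C(F)(F)F
Why: A silyl triflate with a hindered pyridine base is the standard O-silylation of a tertiary alcohol, and the ether should withstand the bases, ozone and radicals used up to step 20.

Step 5
Reactants: 5 triethylsilyl ether of 4
Product: 6 (5R)-2,6,6-trimethyl-5-[2-(triethylsilyloxy)propan-2-yl]cyclohex-1-en-1-yl triflate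
Conditions: LiBH(s-Bu)3, THF, −78 °C; PhNTf2, −78 °C to rt
Reagents that add atoms: N-phenylbis(trifluoromethanesulfonimide), O=S(=O)(N(c1ccccc1)S(=O)(=O)C(F)(F)F)C(F)(F)F
Why: Conjugate hydride addition of the bulky borohydride gives the enolate, which can only point toward the methyl-bearing carbon because the other α-carbon is quaternary, and O-sulfonylation fixes it as the vinyl triflate (reductive enolate trapping).

Step 6
Reactants: 6 (5R)-2,6,6-trimethyl-5-[2-(triethylsilyloxy)propan-2-yl]cyclohex-1-en-1-yl triflate
Product: 7 triethyl({2-[(1R)-2,2,4-trimethylcyclohex-3-en-1-yl]propan-2-yl}oxy)silane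
Conditions: Pd(OAc)2 (cat.), PPh3, HCO2H, Bu3N, DMF, 60 °C
Reagents that add atoms: none
Why: Palladium-catalysed formate hydrogenolysis of a vinyl triflate (oxidative addition to zerovalent palladium, formate exchange, loss of CO2, reductive elimination) replaces OTf by H and leaves the alkene exactly between future C11 and C4.

Step 7
Reactants: 7 triethyl({2-[(1R)-2,2,4-trimethylcyclohex-3-en-1-yl]propan-2-yl}oxy)silane
Product: 9 (3R)-2,2-dimethyl-6-oxo-3-[2-(triethylsilyloxy)propan-2-yl]heptanal, via ozonide 8 (not isolated)
Conditions: O3, CH2Cl2, −78 °C; PPh3, −78 °C to rt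
Reagents that add atoms: ozone, [O-][O+]=O
Why: Ozonolysis with reductive work-up (Criegee mechanism) cleaves the only alkene into the methyl ketone (C4) and the α-quaternary aldehyde (C11) without touching C13.

Step 8
Reactants: 9 (3R)-2,2-dimethyl-6-oxo-3-[2-(triethylsilyloxy)propan-2-yl]heptanal
Product: 10 1-{(4R)-3,3-dimethyl-4-[2-(triethylsilyloxy)propan-2-yl]cyclopent-1-en-1-yl}ethanone
Conditions: KOH (cat.), MeOH, rt to 40 °C
Reagents that add atoms: none
Why: Intramolecular aldol condensation: the aldehyde has no α-hydrogen, and five-membered closure through the ketone methylene C3 is far faster than seven-membered closure through the methyl group, so only the 1-acetylcyclopentene is expected.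

Step 9
Reactants: 10 1-{(4R)-3,3-dimethyl-4-[2-(triethylsilyloxy)propan-2-yl]cyclopent-1-en-1-yl}ethanone
Product: 12 2-allyl-3,3-dimethyl-4-[2-(triethylsilyloxy)propan-2-yl]cyclopentyl methyl ketone (allyl trans to acetyl; allyl trans to the C13 side chain), via enol silane 11 (not isolated)
Conditions: CH2=CHCH2MgBr, CuBr·SMe2, Me3SiCl, THF, −78 °C; 1 M HCl, THF, 0 °C
Reagents that add atoms: allylmagnesium bromide, C=CC[Mg]Br; chlorotrimethylsilane (silicon only in 11), C[Si](C)(C)Cl
Why: Me3SiCl-accelerated conjugate addition of allylcopper to the acetylcyclopentene: the reagent should reach C11 on the ring face opposite the bulky C13 side chain, which sets C11 (H-11 cis to that side chain), and hydrolysis of 11 gives the more stable trans-acetyl epimer at the epimerizable C3.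

Step 10
Reactants: 12 2-allyl-3,3-dimethyl-4-[2-(triethylsilyloxy)propan-2-yl]cyclopentyl methyl ketone
Product: 14 2-{2-acetyl-5,5-dimethyl-4-[2-(triethylsilyloxy)propan-2-yl]cyclopentyl}acetaldehyde, via ozonide 13 (not isolated)
Conditions: O3, CH2Cl2, −78 °C; PPh3, −78 °C to rt
Reagents that add atoms: ozone, [O-][O+]=O
Why: Ozonolysis with reductive work-up of the only alkene shortens the allyl group to the C10–C7 acetaldehyde chain; no stereocentre is affected.

Step 11
Reactants: 14 2-{2-acetyl-5,5-dimethyl-4-[2-(triethylsilyloxy)propan-2-yl]cyclopentyl}acetaldehyde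
Product: 15 cis-1,1-dimethyl-2-[2-(triethylsilyloxy)propan-2-yl]-1,2,3,3a,7,7a-hexahydro-4H-inden-4-one (H-3 and H-11 and the C13 side chain all cis)
Conditions: KOH, MeOH, 0 °C to rt
Reagents that add atoms: none
Why: Intramolecular aldol condensation of a 1,5-keto aldehyde (the closing half of a Robinson annulation): only the methyl carbon (C6) can reach the aldehyde (C7) in an unstrained ring, and C3 equilibrates under the base so that the cis ring fusion can form.

Step 12
Reactants: 16 dimethyl isopropylidenemalonate
Product: 17 dimethyl 2-(prop-1-en-2-yl)malonate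
Conditions: LiN(i-Pr)2, THF, −78 °C; AcOH, −78 °C
Reagents that add atoms: none
Why: Deconjugative protonation: γ-deprotonation gives the extended enolate, which acetic acid protonates kinetically at its α-carbon (C1), leaving the terminal alkene needed in step 13.

Step 13
Reactants: 15 cis-hydrindenone; 17 dimethyl 2-(prop-1-en-2-yl)malonate
Product: 18 cis-hydrindanone bearing the 2-[bis(methoxycarbonyl)methyl]propan-2-yl arm on C7 (arm cis to H-11)
Conditions: 17 (3 equiv), Fe(acac)3 (0.3 equiv), PhSiH3, EtOH, 60 °C
Reagents that add atoms: dimethyl 2-(prop-1-en-2-yl)malonate (17), C=C(C)C(C(=O)OC)C(=O)OC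
Why: Iron-catalysed reductive olefin coupling (hydrogen-atom transfer followed by Giese addition): the iron hydride adds H to the CH2 terminus of 17, and the tertiary C8 radical attacks the unhindered β-carbon C7 of the enone axially and from the convex face, trans to the C11–C12 bond as in 3,5-trans additions to 5-substituted cyclohexenones, which sets C7.

Step 14
Reactants: 18 cis-hydrindanone malonate
Product: 20 cis-hydroazulenone malonate (C4 ketone with C5 and C6 methylene groups; arm on C7), via α-silyl ketone 19 (not isolated)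
Conditions: Me3SiCHN2, BF3·OEt2, CH2Cl2, −78 to −30 °C; 1 M HCl, THF, 0 °C
Reagents that add atoms: (trimethylsilyl)diazomethane, C[Si](C)(C)C=[N+]=[N-]
Why: Lewis acid promoted one-carbon homologation of a ketone (Tiffeneau–Demjanov-type 1,2-shift): the diazo carbon adds to C4, the methylene C6 migrates in preference to the methine C3, and dilute acid removes silicon from 19, so the inserted carbon becomes C5.

Step 15
Reactants: 20 cis-hydroazulenone malonate; 21 geranyl bromide
Product: 22 C5-geranyl hydroazulenone malonate
Conditions: LiN(i-Pr)2 (2.2 equiv), THF, −78 °C; 21, DMPU, −78 to −40 °C; aq. NH4Cl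
Reagents that add atoms: geranyl bromide (21), CC(C)=CCC/C(C)=C/CBr
Why: Dianion alkylation: the first equivalent of amide turns the malonate into its unreactive enolate (which also shields the esters), the second deprotonates the ketone kinetically at the C5 methylene rather than the C3 methine, and the far more nucleophilic ketone enolate takes up the allylic bromide by SN2 with the E-alkene intact; the C5 configuration is of no consequence.

Step 16
Reactants: 22 C5-geranyl hydroazulenone malonate
Product: 24 bis(tert-butyldimethylsilyl) malonate of the hydroazulenone, via malonic acid 23 (not isolated)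
Conditions: NaSEt, DMF, 60 °C; 1 M HCl; t-BuMe2SiCl, imidazole, DMF, rt
Reagents that add atoms: tert-butyldimethylsilyl chloride, CC(C)(C)[Si](C)(C)Cl
Why: Thiolate cleaves both methyl esters by SN2 attack at the methyl carbon, which avoids the hindered carbonyl groups and any hydroxide or alkoxide that could start a premature Dieckmann closure, and the crude acid is capped as its silyl esters.

Step 17
Reactants: 24 bis(tert-butyldimethylsilyl) malonate; 25 benzoyl chloride
Product: 26 bis(tert-butyldimethylsilyl) benzoylmalonate of the hydroazulenone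
Conditions: KN(SiMe3)2 (1.05 equiv), THF, −78 °C; 25, −78 to 0 °C
Reagents that add atoms: benzoyl chloride (25), O=C(Cl)c1ccccc1
Why: C-acylation of a bis(silyl) malonate enolate with an acid chloride, a known entry to acylmalonates: one equivalent of base removes only H-1, about ten pK units more acidic than the ketone α-hydrogens, and C1 is not yet stereogenic because its two ester groups are alike.

Step 18
Reactants: 26 bis(tert-butyldimethylsilyl) benzoylmalonate
Product: 28 bis(pentafluorophenyl) benzoylmalonate of the C5-geranyl cis-hydroazulenone, via bis(acid chloride) 27 (not isolated)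
Conditions: (COCl)2, DMF (cat.), CH2Cl2, 0 °C to rt; evaporate; C6F5OH, pyridine, CH2Cl2, 0 °C
Reagents that add atoms: pentafluorophenol, Oc1c(F)c(F)c(F)c(F)c1F; oxalyl chloride (chlorine only in 27), O=C(Cl)C(=O)Cl
Why: Oxalyl chloride with catalytic DMF converts silyl esters directly into acid chlorides under neutral conditions, so neither a free benzoylmalonic acid (decarboxylation) nor a nucleophile able to debenzoylate C1 is ever present, and pentafluorophenol with pyridine then gives the active esters by acyl substitution.

Step 19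
Reactants: 28 bis(pentafluorophenyl) benzoylmalonate of the C5-geranyl cis-hydroazulenone
Product: 30 triethylsilyl ether of the target, via bicyclic diketo ester 29 (not isolated)
Conditions: LiN(SiMe3)2 (2.3 equiv), THF (0.005 M, slow addition of 28 to the base), −78 to 0 °C; aq. NH4Cl
Reagents that add atoms: none
Why: LiN(SiMe3)2 enolizes the C4 ketone, the C5 enolate attacks one pentafluorophenyl ester on C1, expels C6F5OLi and gives 29, in which C5 is quaternary, so the second equivalent of base can enolize only toward C3, whose attack on the remaining ester completes the cage (an initial C3 enolate reaches the same product by proton exchange or by the slower seven-ring closure). The closest known reactions are the Effenberger α,α′-diacylation of ketone enol derivatives with malonyl dichloride and the C-acylation of ketone enolates with pentafluorophenyl esters. Ring B (C1, C9, C5–C8) closes 6-exo-trig at the ester carbonyl, ring A (C1–C5, C9) closes in the same mode, and the same C2–C3 bond closes the second seven-membered ring (C1, C2, C3, C11, C10, C7, C8). C5 and C3 are set because the three-atom link C7–C8–C1 can bring the acyl carbons only to the ring face that carries the arm (the face of H-11), and C1 is set in the first closure, where the rotamer with benzoyl anti to C7 puts one ester over C5 and leaves the other axial under C3. The step needs C- rather than O-acylation, which ring size secures (six-membered diketones against eight- and nine-membered enol lactones), and it needs irreversibility, which the weakly basic and weakly nucleophilic pentafluorophenoxide provides for products that cannot be stored as enolates. Because C1 carries no hydrogen, neither ketene formation nor quenching of the ketone enolate can compete.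

Step 20
Reactants: 30 triethylsilyl ether of the target
Product: 31 target CNP0164095.1
Conditions: HF·pyridine, pyridine, THF, 0 °C to rt
Reagents that add atoms: none
Why: Fluoride-driven cleavage of the tertiary triethylsilyl ether under weakly acidic, buffered conditions should avoid the retro-Claisen opening that basic fluoride sources could cause in the non-enolizable tetraketone; no stereocentre is touched.

Compound list
1 | (R)-(−)-carvone, (5R)-2-methyl-5-(prop-1-en-2-yl)cyclohex-2-en-1-one | CC1=CC[C@@H](C(C)=C)CC1=O | starting material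
2 | (5R,6S)-6-methylcarvone (methyl trans to isopropenyl) | CC1=CC[C@@H](C(C)=C)[C@H](C)C1=O | intermediate
3 | (5S)-6,6-dimethylcarvone, 2,6,6-trimethyl-5-(prop-1-en-2-yl)cyclohex-2-en-1-one | CC1=CC[C@@H](C(C)=C)C(C)(C)C1=O | intermediate
4 | (5R)-5-(2-hydroxypropan-2-yl)-2,6,6-trimethylcyclohex-2-en-1-one | CC1=CC[C@@H](C(C)(C)O)C(C)(C)C1=O | intermediate
5 | (5R)-2,6,6-trimethyl-5-[2-(triethylsilyloxy)propan-2-yl]cyclohex-2-en-1-one | CC1=CC[C@@H](C(C)(C)O[Si](CC)(CC)CC)C(C)(C)C1=O | intermediate
6 | (5R)-2,6,6-trimethyl-5-[2-(triethylsilyloxy)propan-2-yl]cyclohex-1-en-1-yl triflate | CC1=C(OS(=O)(=O)C(F)(F)F)C(C)(C)[C@H](C(C)(C)O[Si](CC)(CC)CC)CC1 | intermediate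
7 | triethyl({2-[(1R)-2,2,4-trimethylcyclohex-3-en-1-yl]propan-2-yl}oxy)silane | CC1=CC(C)(C)[C@H](C(C)(C)O[Si](CC)(CC)CC)CC1 | intermediate
8 | bicyclic 1,2,4-trioxolane (ozonide) of 7, C13 as in 7, ozonide carbons undefined | CC12CC[C@@H](C(C)(C)O[Si](CC)(CC)CC)C(C)(C)C(OO1)O2 | intermediate
9 | (3R)-2,2-dimethyl-6-oxo-3-[2-(triethylsilyloxy)propan-2-yl]heptanal | CC(=O)CC[C@@H](C(C)(C)O[Si](CC)(CC)CC)C(C)(C)C=O | intermediate
10 | 1-{(4R)-3,3-dimethyl-4-[2-(triethylsilyloxy)propan-2-yl]cyclopent-1-en-1-yl}ethanone | CC(=O)C1=CC(C)(C)[C@H](C(C)(C)O[Si](CC)(CC)CC)C1 | intermediate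
11 | trimethylsilyl enol ether (C3=C4) of 12, allyl on C11 trans to the C13 side chain, enol ether geometry undefined | C=CC[C@H]1C(C)(C)[C@H](C(C)(C)O[Si](CC)(CC)CC)CC1=C(C)O[Si](C)(C)C | intermediate
12 | 2-allyl-3,3-dimethyl-4-[2-(triethylsilyloxy)propan-2-yl]cyclopentyl methyl ketone, allyl (C11) trans to acetyl (C3) and trans to the C13 side chain | C=CC[C@H]1C(C)(C)[C@H](C(C)(C)O[Si](CC)(CC)CC)C[C@@H]1C(C)=O | intermediate
13 | 1,2,4-trioxolane (ozonide) of 12, ring stereocentres as in 12 | C1OC(C[C@H]2C(C)(C)[C@H](C(C)(C)O[Si](CC)(CC)CC)C[C@@H]2C(C)=O)OO1 | intermediate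
14 | 2-{2-acetyl-5,5-dimethyl-4-[2-(triethylsilyloxy)propan-2-yl]cyclopentyl}acetaldehyde, stereocentres as in 12 | O=CC[C@H]1C(C)(C)[C@H](C(C)(C)O[Si](CC)(CC)CC)C[C@@H]1C(C)=O | intermediate
15 | cis-1,1-dimethyl-2-[2-(triethylsilyloxy)propan-2-yl]-1,2,3,3a,7,7a-hexahydro-4H-inden-4-one; H-3, H-11 and the C13 side chain on one face | O=C1C=CC[C@H]2C(C)(C)[C@H](C(C)(C)O[Si](CC)(CC)CC)C[C@@H]12 | intermediate
16 | dimethyl isopropylidenemalonate | COC(=O)C(=C(C)C)C(=O)OC | starting material
17 | dimethyl 2-(prop-1-en-2-yl)malonate | C=C(C)C(C(=O)OC)C(=O)OC | intermediate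
18 | cis-hydrindan-4-one of 15 carrying on C7 the 2-[bis(methoxycarbonyl)methyl]propan-2-yl arm, arm cis to H-11 and H-3 | O=C1C[C@H](C(C)(C)C(C(=O)OC)C(=O)OC)C[C@H]2C(C)(C)[C@H](C(C)(C)O[Si](CC)(CC)CC)C[C@@H]12 | intermediate
19 | ring-expanded ketone with Me3Si on C5 (C5 undefined), other centres as in 18 | O=C1C([Si](C)(C)C)C[C@H](C(C)(C)C(C(=O)OC)C(=O)OC)C[C@H]2C(C)(C)[C@H](C(C)(C)O[Si](CC)(CC)CC)C[C@@H]12 | intermediate
20 | cis-hydroazulenone (C4 ketone) with the dimethyl malonate arm on C7, arm cis to H-11 | O=C1CC[C@H](C(C)(C)C(C(=O)OC)C(=O)OC)C[C@H]2C(C)(C)[C@H](C(C)(C)O[Si](CC)(CC)CC)C[C@@H]12 | intermediate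
21 | geranyl bromide | CC(C)=CCC/C(C)=C/CBr | starting material
22 | 20 with an (E)-geranyl group on C5 (one C5 epimer drawn) | CC(C)=CCC/C(C)=C/C[C@H]1C[C@H](C(C)(C)C(C(=O)OC)C(=O)OC)C[C@H]2C(C)(C)[C@H](C(C)(C)O[Si](CC)(CC)CC)C[C@H]2C1=O | intermediate
23 | malonic acid corresponding to 22 | CC(C)=CCC/C(C)=C/C[C@H]1C[C@H](C(C)(C)C(C(=O)O)C(=O)O)C[C@H]2C(C)(C)[C@H](C(C)(C)O[Si](CC)(CC)CC)C[C@H]2C1=O | intermediate
24 | bis(tert-butyldimethylsilyl) ester of 23 | CC(C)=CCC/C(C)=C/C[C@H]1C[C@H](C(C)(C)C(C(=O)O[Si](C)(C)C(C)(C)C)C(=O)O[Si](C)(C)C(C)(C)C)C[C@H]2C(C)(C)[C@H](C(C)(C)O[Si](CC)(CC)CC)C[C@H]2C1=O | intermediate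
25 | benzoyl chloride | O=C(Cl)c1ccccc1 | starting material
26 | 24 with benzoyl on C1 | CC(C)=CCC/C(C)=C/C[C@H]1C[C@H](C(C)(C)C(C(=O)c2ccccc2)(C(=O)O[Si](C)(C)C(C)(C)C)C(=O)O[Si](C)(C)C(C)(C)C)C[C@H]2C(C)(C)[C@H](C(C)(C)O[Si](CC)(CC)CC)C[C@H]2C1=O | intermediate
27 | benzoylmalonyl dichloride corresponding to 26 | CC(C)=CCC/C(C)=C/C[C@H]1C[C@H](C(C)(C)C(C(=O)c2ccccc2)(C(=O)Cl)C(=O)Cl)C[C@H]2C(C)(C)[C@H](C(C)(C)O[Si](CC)(CC)CC)C[C@H]2C1=O | intermediate
28 | cis-hydroazulenone with C5 geranyl and the C7-tethered bis(pentafluorophenyl) benzoylmalonate | CC(C)=CCC/C(C)=C/C[C@H]1C[C@H](C(C)(C)C(C(=O)c2ccccc2)(C(=O)Oc2c(F)c(F)c(F)c(F)c2F)C(=O)Oc2c(F)c(F)c(F)c(F)c2F)C[C@H]2C(C)(C)[C@H](C(C)(C)O[Si](CC)(CC)CC)C[C@H]2C1=O | intermediate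
29 | ring B closed (C5–C9 formed): bicyclo[4.3.1] 4,9-diketone with benzoyl equatorial and the remaining pentafluorophenyl ester axial on C1 | CC(C)=CCC/C(C)=C/C[C@@]12C[C@H](C(C)(C)[C@@](C(=O)c3ccccc3)(C(=O)Oc3c(F)c(F)c(F)c(F)c3F)C2=O)C[C@H]3C(C)(C)[C@H](C(C)(C)O[Si](CC)(CC)CC)C[C@H]3C1=O | intermediate
30 | triethylsilyl ether of the target | CC(C)=CCC/C(C)=C/C[C@@]12C[C@H]3C[C@H]4C(C)(C)[C@H](C(C)(C)O[Si](CC)(CC)CC)C[C@]4(C1=O)C(=O)[C@@](C(=O)c1ccccc1)(C2=O)C3(C)C | intermediate
31 | CNP0164095.1 | CC(C)=CCC/C(C)=C/C[C@@]12C[C@H]3C[C@H]4C(C)(C)[C@H](C(C)(C)O)C[C@]4(C1=O)C(=O)[C@@](C(=O)c1ccccc1)(C2=O)C3(C)C | target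

Total step count: 20. Longest linear sequence: 19 (steps 1–11 and 13–20; step 12 is a side branch).

Steps most likely to fail

Step 19.
- Risk: the sequence may stall after the first closure, may take up the wrong one of the two diastereotopic esters, or may lose active ester and benzoyl groups to the amide base.
- Fallback: it sets out from 28 and separates the two closures, using no amide base. Soft enolization with MgBr2·OEt2 and i-Pr2NEt in CH2Cl2, a known way to acylate ketones with pentafluorophenyl esters, should close only ring B and allow 29 to be isolated and its C1 epimers sorted.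
- Me3SiOSO2CF3 and Et3N then convert the only enolizable position of 29 into the C3=C4 trimethylsilyl enol ether F1.
- Catalytic Bu4N[Ph3SiF2] releases the C3 enolate next to the axial ester, so that silyl transfer to pentafluorophenoxide drives the second acylation. The route is rejoined at 30.

Step 17.
- Risk: C-acylation at the very hindered malonate carbon may lose out to O-acylation or to silyl transfer from the esters.
- Fallback: it sets out from 22 and replaces steps 16–18. Me2AlSEt (from AlMe3 and EtSH) in CH2Cl2 exchanges both methyl esters to give the bis(S-ethyl) dithiomalonate F2. F2 is several pK units more acidic and is enolized by MgBr2·OEt2 and i-Pr2NEt as a magnesium chelate that holds both carbonyl groups away from C1.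
- Benzoyl chloride 25 then gives the benzoyl dithiomalonate F3.
- Thiophilic activation with AgOSO2CF3 in the presence of C6F5OH and 2,6-di-tert-butylpyridine exchanges both thioesters without any nucleophile that could debenzoylate C1. The route is rejoined at 28.

Step 13.
- Risk: isomerization of the donor alkene back into conjugation and simple reduction of the enone may outrun the cross-coupling.
- Fallback: it sets out from 16 and makes the same C8 radical by halogen abstraction instead of hydrogen-atom transfer. HBr in AcOH adds to 16 to give the tertiary bromide dimethyl 2-(2-bromopropan-2-yl)malonate F4.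
- Slow addition of (Me3Si)3SiH and AIBN to F4 and 15 in benzene at 80 °C (Giese addition) should deliver the arm to C7 with the same facial preference. The route is rejoined at 18.

Further compounds
F1 | step 19 | C3=C4 trimethylsilyl enol ether of 29 | CC(C)=CCC/C(C)=C/C[C@@]12C[C@H](C(C)(C)[C@@](C(=O)c3ccccc3)(C(=O)Oc3c(F)c(F)c(F)c(F)c3F)C2=O)C[C@H]3C(C)(C)[C@H](C(C)(C)O[Si](CC)(CC)CC)CC3=C1O[Si](C)(C)C
F2 | step 17 | bis(S-ethyl) dithiomalonate analogue of 22 | CC(C)=CCC/C(C)=C/C[C@H]1C[C@H](C(C)(C)C(C(=O)SCC)C(=O)SCC)C[C@H]2C(C)(C)[C@H](C(C)(C)O[Si](CC)(CC)CC)C[C@H]2C1=O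
F3 | step 17 | bis(S-ethyl) benzoyldithiomalonate analogue of 28 | CC(C)=CCC/C(C)=C/C[C@H]1C[C@H](C(C)(C)C(C(=O)c2ccccc2)(C(=O)SCC)C(=O)SCC)C[C@H]2C(C)(C)[C@H](C(C)(C)O[Si](CC)(CC)CC)C[C@H]2C1=O
F4 | step 13 | dimethyl 2-(2-bromopropan-2-yl)malonate | COC(=O)C(C(=O)OC)C(C)(C)Br
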